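**Strategy**

Everything rests on making ring C of the upper epicatechin gallate unit from three pieces: the C3–C4 bond and the aryl ether bond O1–C8a are formed in one pot when an α-alkoxy aryl ketone and two molecules of a 2-fluorobenzaldehyde undergo an asymmetric aldol–Tishchenko reaction and the C2 alkoxide so released closes the ring by SNAr. The step exploits the syn C2–O/C3–O pattern of the 2,3-cis ring C and the benzylic C4 carbon: its Tishchenko ester is the leaving group for a later 4β→8 coupling with a middle–lower dimer made from (−)-epigallocatechin and (+)-catechin.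

Key step: step 5

Remark on the structure: the target is read as epicatechin gallate-(4β→8)-epigallocatechin gallate-(4β→8)-catechin gallate (upper and middle units 2R,3R, lower unit 2R,3S); atoms carry flavan numbers, Bn is benzyl and PMB is 4-methoxybenzyl.
Assumption: the binaphthoxide ligand antipode that furnishes the absolute sense drawn for 12 is the one used.

**Route**

Step 1
Reactants: 1 5-fluorobenzene-1,3-diol
Product: 2 1,3-bis(benzyloxy)-5-fluorobenzene
Conditions: BnBr, K2CO3, acetone, reflux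
Reagents that add atoms: benzyl bromide BrCc1ccccc1
Why: Williamson ether synthesis on both phenols masks the future 5- and 7-hydroxyls as hydrogenolysable benzyl ethers.

Step 2
Reactants: 2 1,3-bis(benzyloxy)-5-fluorobenzene
Product: 4 2,4-bis(benzyloxy)-6-fluorobenzaldehyde, via iminium chloride 3 (not isolated)
Conditions: POCl3, DMF, 0 to 60 °C; then aq. NaOAc
Reagents that add atoms: N,N-dimethylformamide CN(C)C=O; water O
Why: Vilsmeier–Haack formylation should go para to one benzyloxy group and ortho to the other, at the less hindered doubly activated carbon next to fluorine, and the iminium salt is hydrolysed on work-up.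

Step 3
Reactants: 5 (4-methoxyphenyl)methanol; 6 2-chloro-N-methoxy-N-methylacetamide
Product: 7 N-methoxy-2-[(4-methoxybenzyl)oxy]-N-methylacetamide
Conditions: NaH, THF, 0 °C to rt, Bu4NI (cat.)
Reagents that add atoms: none
Why: Williamson etherification of the sodium alkoxide with the activated α-chloro amide gives the PMB-protected glycolic Weinreb amide.

Step 4
Reactants: 8 1,2-bis(benzyloxy)-4-bromobenzene; 7 N-methoxy-2-[(4-methoxybenzyl)oxy]-N-methylacetamide
Product: 10 1-[3,4-bis(benzyloxy)phenyl]-2-[(4-methoxybenzyl)oxy]ethan-1-one, via aryllithium 9 (not isolated)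
Conditions: n-BuLi, THF, −78 °C; then 7, −78 to 0 °C; aq. NH4Cl
Reagents that add atoms: none
Why: Bromine–lithium exchange followed by Weinreb ketone synthesis, in which the chelated tetrahedral intermediate prevents over-addition.

Step 5
Reactants: 10 1-[3,4-bis(benzyloxy)phenyl]-2-[(4-methoxybenzyl)oxy]ethan-1-one; 4 2,4-bis(benzyloxy)-6-fluorobenzaldehyde (2.1 equiv)
Product: 13 (2R,3S,4R)-5,7-bis(benzyloxy)-2-[3,4-bis(benzyloxy)phenyl]-3-[(4-methoxybenzyl)oxy]-3,4-dihydro-2H-chromen-4-yl 2,4-bis(benzyloxy)-6-fluorobenzoate (2,3-cis-3,4-cis), via anti-aldol adduct 11 (not isolated), via diol monoester 12 (not isolated)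
Conditions: LaLi3(binaphthoxide)3 (10 mol %, catalyst enantiomer chosen for (1R,2S,3R)-12), THF, rt; then KN(SiMe3)2 (1.2 equiv), 18-crown-6, DMF, 60 °C, same flask, high dilution
Reagents that add atoms: none
Why: Proposed new method: the LaLi3(binaphthoxide)3 complex makes the enolate of 10, which adds reversibly to 4 (C3–C4 bond), the aldolate picks up a second molecule of 4, and the hemiacetal passes hydride to the C2 ketone through a chair-like six-membered transition state; KN(SiMe3)2 then turns the freed C2 hydroxyl into the alkoxide, which displaces fluoride at C8a (O1–C8a bond) by addition–elimination. The closest known reaction types are the catalytic asymmetric aldol–Tishchenko reaction of aryl ketones with aryl aldehydes and the alkoxide SNAr closure of chromans on fluoroarenes, whose merger in one flask with an α-alkoxy ketone is the new element. Ring C closes in the 6-exo mode through a Meisenheimer intermediate. C3 is fixed by the aldol equilibrium, because only the anti aldolate, with the OPMB group equatorial in the hydride-transfer chair, is reduced fast, so syn and anti aldolates funnel into one isomer; C2 is fixed by the internal 1,3-anti hydride delivery, which places the C2 and C3 oxygens syn and therefore gives 2,3-cis ring C with retention at C2; the absolute sense comes from the binaphthoxide ligand, and C4 (formed 3,4-cis) is erased later by ionisation. The step needs O1 to be the only oxygen that arylates: O3 is capped as the PMB ether and the C4 oxygen is either acylated or, after acyl migration, could only close a four-membered ring, so both acyl isomers drain through the C2 alkoxide. Intermolecular substitution at the carbonyl-activated fluoroarenes is held back by high dilution and by the twist of the 2,6-disubstituted aroyl groups.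

Step 6
Reactants: 13 3-O-PMB flavan-4-yl ester (key-step product)
Product: 14 (2R,3S,4R)-5,7-bis(benzyloxy)-2-[3,4-bis(benzyloxy)phenyl]-3-hydroxy-3,4-dihydro-2H-chromen-4-yl 2,4-bis(benzyloxy)-6-fluorobenzoate
Conditions: DDQ, CH2Cl2/pH 7 buffer, 0 °C
Reagents that add atoms: none
Why: Oxidative PMB cleavage through the 4-methoxybenzylic oxocarbenium ion should free O3 while the less electron-rich benzyl ethers, the ester and the three stereocenters stay untouched.

Step 7
Reactants: 14 3-hydroxyflavan-4-yl ester; 15 3,4,5-tris(benzyloxy)benzoyl chloride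
Product: 16 (2R,3S,4R)-5,7-bis(benzyloxy)-2-[3,4-bis(benzyloxy)phenyl]-4-{[2,4-bis(benzyloxy)-6-fluorobenzoyl]oxy}-3,4-dihydro-2H-chromen-3-yl 3,4,5-tris(benzyloxy)benzoate
Conditions: Et3N, DMAP (cat.), CH2Cl2, 0 °C
Reagents that add atoms: none
Why: DMAP-catalysed acylation of the 3-hydroxyl with the acid chloride installs the protected galloyl ester with retention at C3 and should be faster than migration of the neighbouring C4 ester.

Step 8
Reactants: 17 (+)-catechin
Product: 18 5,7,3',4'-tetra-O-benzyl-(+)-catechin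
Conditions: BnBr, K2CO3, DMF, rt, argon
Reagents that add atoms: benzyl bromide BrCc1ccccc1
Why: Williamson benzylation of the four phenols, which K2CO3 deprotonates while the aliphatic 3-hydroxyl and the 2R,3S centers are left alone.

Step 9
Reactants: 18 5,7,3',4'-tetra-O-benzyl-(+)-catechin; 15 3,4,5-tris(benzyloxy)benzoyl chloride
Product: 19 5,7,3',4'-tetra-O-benzyl-(+)-catechin 3-O-[3,4,5-tris(benzyloxy)benzoate]
Conditions: Et3N, DMAP (cat.), CH2Cl2, rt
Reagents that add atoms: none
Why: DMAP-catalysed acylation of the equatorial 3-hydroxyl gives the protected lower-unit gallate with retention at C3.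

Step 10
Reactants: 20 (−)-epigallocatechin
Product: 21 5,7,3',4',5'-penta-O-benzyl-(−)-epigallocatechin
Conditions: BnBr, K2CO3, DMF, 0 °C to rt, argon
Reagents that add atoms: benzyl bromide BrCc1ccccc1
Why: Williamson benzylation of the five phenols, which K2CO3 deprotonates under argon while the aliphatic 3-hydroxyl and the 2R,3R centers are left alone.

Step 11
Reactants: 21 5,7,3',4',5'-penta-O-benzyl-(−)-epigallocatechin; 15 3,4,5-tris(benzyloxy)benzoyl chloride
Product: 22 5,7,3',4',5'-penta-O-benzyl-(−)-epigallocatechin 3-O-[3,4,5-tris(benzyloxy)benzoate] (octa-O-benzyl-EGCG)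
Conditions: Et3N, DMAP (cat.), CH2Cl2, rt
Reagents that add atoms: none
Why: DMAP-catalysed acylation of the axial 3-hydroxyl with the acid chloride gives the protected middle-unit gallate with retention at C3.

Step 12
Reactants: 22 octa-O-benzyl-EGCG
Product: 23 4β-(2-ethoxyethoxy)-octa-O-benzyl-EGCG (2R,3R,4S)
Conditions: DDQ, 2-ethoxyethanol, CH2Cl2, rt
Reagents that add atoms: 2-ethoxyethanol CCOCCO
Why: DDQ abstracts hydride from benzylic C4 (oxidative C–H etherification through the 5,7-dialkoxy-stabilised cation) and the alcohol adds on the face opposite the C2 aryl and C3 ester groups, giving the 3,4-trans 4β ether.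

Step 13
Reactants: 23 4β-(2-ethoxyethoxy)-octa-O-benzyl-EGCG; 19 tetra-O-benzylcatechin tri-O-benzylgallate (4 equiv)
Product: 24 benzylated middle–lower dimer, octa-O-benzyl-EGCG-(4β→8)-[tetra-O-benzylcatechin 3-O-tri-O-benzylgallate]
Conditions: Me3SiOTf (cat.), CH2Cl2, −78 °C
Reagents that add atoms: none
Why: Lewis acid ionisation of the C4 ether gives the benzylic cation (SN1 Friedel–Crafts alkylation), which C8 of 19 attacks anti to the participating 3-O-galloyl group and the C2 aryl, so the middle C4 is set 3,4-trans (4β).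

Step 14
Reactants: 16 upper-unit electrophile; 24 benzylated middle–lower dimer (2.5 equiv)
Product: 25 fully benzylated trimer (22 benzyl ethers)
Conditions: Me3SiOTf (cat.), CH2Cl2, −78 to −40 °C, slow addition of 16
Reagents that add atoms: none
Why: The C4 ester of 16 ionises whatever its configuration (SN1 Friedel–Crafts alkylation) and the 3-O-galloyl carbonyl bridges the cation on the face it shares with the C2 aryl, so C8 of the middle unit of 24, its most nucleophilic free position, attacks from the other face and sets the upper C4 as 4β (3,4-trans).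

Step 15
Reactants: 25 fully benzylated trimer
Product: 26 target trimer CNP0321910.1
Conditions: H2 (1 atm), Pd(OH)2/C, THF/MeOH/H2O, rt
Reagents that add atoms: none
Why: Hydrogenolysis of the 22 benzyl ethers under neutral conditions should leave the three galloyl esters, both interflavan bonds and all eight stereocenters untouched.

**Compound list**

1 | 5-fluorobenzene-1,3-diol | Oc1cc(O)cc(F)c1 | starting material
2 | 1,3-bis(benzyloxy)-5-fluorobenzene | Fc1cc(OCc2ccccc2)cc(OCc2ccccc2)c1 | intermediate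
3 | N-[2,4-bis(benzyloxy)-6-fluorobenzylidene]-N-methylmethanaminium chloride (iminium chloride; not isolated) | C[N+](C)=Cc1c(F)cc(OCc2ccccc2)cc1OCc1ccccc1.[Cl-] | intermediate
4 | 2,4-bis(benzyloxy)-6-fluorobenzaldehyde | O=Cc1c(F)cc(OCc2ccccc2)cc1OCc1ccccc1 | intermediate
5 | (4-methoxyphenyl)methanol | COc1ccc(CO)cc1 | starting material
6 | 2-chloro-N-methoxy-N-methylacetamide | CON(C)C(=O)CCl | starting material
7 | N-methoxy-2-[(4-methoxybenzyl)oxy]-N-methylacetamide | CON(C)C(=O)COCc1ccc(OC)cc1 | intermediate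
8 | 1,2-bis(benzyloxy)-4-bromobenzene | Brc1ccc(OCc2ccccc2)c(OCc2ccccc2)c1 | starting material
9 | [3,4-bis(benzyloxy)phenyl]lithium (aryllithium; not isolated) | [Li]c1ccc(OCc2ccccc2)c(OCc2ccccc2)c1 | intermediate
10 | 1-[3,4-bis(benzyloxy)phenyl]-2-[(4-methoxybenzyl)oxy]ethan-1-one | O=C(COCc1ccc(OC)cc1)c1ccc(OCc2ccccc2)c(OCc2ccccc2)c1 | intermediate
11 | (2R,3R)-3-[2,4-bis(benzyloxy)-6-fluorophenyl]-1-[3,4-bis(benzyloxy)phenyl]-3-hydroxy-2-[(4-methoxybenzyl)oxy]propan-1-one (anti-aldol adduct; not isolated) | O[C@H](c1c(F)cc(OCc2ccccc2)cc1OCc1ccccc1)[C@@H](OCc1ccc(OC)cc1)C(=O)c1ccc(OCc2ccccc2)c(OCc2ccccc2)c1 | intermediate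
12 | (1R,2S,3R)-1-[2,4-bis(benzyloxy)-6-fluorophenyl]-3-[3,4-bis(benzyloxy)phenyl]-3-hydroxy-2-[(4-methoxybenzyl)oxy]propyl 2,4-bis(benzyloxy)-6-fluorobenzoate (diol monoester; not isolated) | O=C(c1c(F)cc(OCc2ccccc2)cc1OCc1ccccc1)O[C@H](c1c(F)cc(OCc2ccccc2)cc1OCc1ccccc1)[C@@H](OCc1ccc(OC)cc1)[C@H](O)c1ccc(OCc2ccccc2)c(OCc2ccccc2)c1 | intermediate
13 | (2R,3S,4R)-5,7-bis(benzyloxy)-2-[3,4-bis(benzyloxy)phenyl]-3-[(4-methoxybenzyl)oxy]-3,4-dihydro-2H-chromen-4-yl 2,4-bis(benzyloxy)-6-fluorobenzoate (2,3-cis-3,4-cis) | O=C(c1c(F)cc(OCc2ccccc2)cc1OCc1ccccc1)O[C@@H]1c2c(OCc3ccccc3)cc(OCc3ccccc3)cc2O[C@H](c2ccc(OCc3ccccc3)c(OCc3ccccc3)c2)[C@@H]1OCc1ccc(OC)cc1 | intermediate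
14 | (2R,3S,4R)-5,7-bis(benzyloxy)-2-[3,4-bis(benzyloxy)phenyl]-3-hydroxy-3,4-dihydro-2H-chromen-4-yl 2,4-bis(benzyloxy)-6-fluorobenzoate | O=C(c1c(F)cc(OCc2ccccc2)cc1OCc1ccccc1)O[C@@H]1c2c(OCc3ccccc3)cc(OCc3ccccc3)cc2O[C@H](c2ccc(OCc3ccccc3)c(OCc3ccccc3)c2)[C@@H]1O | intermediate
15 | 3,4,5-tris(benzyloxy)benzoyl chloride | O=C(Cl)c1cc(OCc2ccccc2)c(OCc2ccccc2)c(OCc2ccccc2)c1 | starting material
16 | (2R,3S,4R)-5,7-bis(benzyloxy)-2-[3,4-bis(benzyloxy)phenyl]-4-{[2,4-bis(benzyloxy)-6-fluorobenzoyl]oxy}-3,4-dihydro-2H-chromen-3-yl 3,4,5-tris(benzyloxy)benzoate (upper-unit electrophile) | O=C(c1c(F)cc(OCc2ccccc2)cc1OCc1ccccc1)O[C@@H]1c2c(OCc3ccccc3)cc(OCc3ccccc3)cc2O[C@H](c2ccc(OCc3ccccc3)c(OCc3ccccc3)c2)[C@@H]1OC(=O)c1cc(OCc2ccccc2)c(OCc2ccccc2)c(OCc2ccccc2)c1 | intermediate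
17 | (+)-catechin, (2R,3S) | O[C@H]1Cc2c(O)cc(O)cc2O[C@@H]1c1ccc(O)c(O)c1 | starting material
18 | 5,7,3',4'-tetra-O-benzyl-(+)-catechin | O[C@H]1Cc2c(OCc3ccccc3)cc(OCc3ccccc3)cc2O[C@@H]1c1ccc(OCc2ccccc2)c(OCc2ccccc2)c1 | intermediate
19 | 5,7,3',4'-tetra-O-benzyl-(+)-catechin 3-O-[3,4,5-tris(benzyloxy)benzoate] | O=C(O[C@H]1Cc2c(OCc3ccccc3)cc(OCc3ccccc3)cc2O[C@@H]1c1ccc(OCc2ccccc2)c(OCc2ccccc2)c1)c1cc(OCc2ccccc2)c(OCc2ccccc2)c(OCc2ccccc2)c1 | intermediate
20 | (−)-epigallocatechin, (2R,3R) | O[C@@H]1Cc2c(O)cc(O)cc2O[C@@H]1c1cc(O)c(O)c(O)c1 | starting material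
21 | 5,7,3',4',5'-penta-O-benzyl-(−)-epigallocatechin | O[C@@H]1Cc2c(OCc3ccccc3)cc(OCc3ccccc3)cc2O[C@@H]1c1cc(OCc2ccccc2)c(OCc2ccccc2)c(OCc2ccccc2)c1 | intermediate
22 | 5,7,3',4',5'-penta-O-benzyl-(−)-epigallocatechin 3-O-[3,4,5-tris(benzyloxy)benzoate] (octa-O-benzyl-EGCG) | O=C(O[C@@H]1Cc2c(OCc3ccccc3)cc(OCc3ccccc3)cc2O[C@@H]1c1cc(OCc2ccccc2)c(OCc2ccccc2)c(OCc2ccccc2)c1)c1cc(OCc2ccccc2)c(OCc2ccccc2)c(OCc2ccccc2)c1 | intermediate
23 | 4β-(2-ethoxyethoxy)-octa-O-benzyl-EGCG, (2R,3R,4S), 3,4-trans | O=C(O[C@@H]1[C@@H](OCCOCC)c2c(OCc3ccccc3)cc(OCc3ccccc3)cc2O[C@@H]1c1cc(OCc2ccccc2)c(OCc2ccccc2)c(OCc2ccccc2)c1)c1cc(OCc2ccccc2)c(OCc2ccccc2)c(OCc2ccccc2)c1 | intermediate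
24 | benzylated middle–lower dimer: epigallocatechin gallate-(4β→8)-catechin gallate with all 15 phenols as benzyl ethers | O=C(O[C@@H]1[C@@H](c2c(OCc4ccccc4)cc(OCc4ccccc4)c3c2O[C@H](c2ccc(OCc4ccccc4)c(OCc4ccccc4)c2)[C@@H](OC(=O)c2cc(OCc4ccccc4)c(OCc4ccccc4)c(OCc4ccccc4)c2)C3)c2c(OCc3ccccc3)cc(OCc3ccccc3)cc2O[C@@H]1c1cc(OCc2ccccc2)c(OCc2ccccc2)c(OCc2ccccc2)c1)c1cc(OCc2ccccc2)c(OCc2ccccc2)c(OCc2ccccc2)c1 | intermediate
25 | fully benzylated trimer: epicatechin gallate-(4β→8)-epigallocatechin gallate-(4β→8)-catechin gallate with all 22 phenols as benzyl ethers | O=C(O[C@@H]1[C@@H](c2c(OCc4ccccc4)cc(OCc4ccccc4)c3c2O[C@H](c2ccc(OCc4ccccc4)c(OCc4ccccc4)c2)[C@@H](OC(=O)c2cc(OCc4ccccc4)c(OCc4ccccc4)c(OCc4ccccc4)c2)C3)c2c(OCc3ccccc3)cc(OCc3ccccc3)c([C@H]3c4c(OCc5ccccc5)cc(OCc5ccccc5)cc4O[C@H](c4ccc(OCc5ccccc5)c(OCc5ccccc5)c4)[C@@H]3OC(=O)c3cc(OCc4ccccc4)c(OCc4ccccc4)c(OCc4ccccc4)c3)c2O[C@@H]1c1cc(OCc2ccccc2)c(OCc2ccccc2)c(OCc2ccccc2)c1)c1cc(OCc2ccccc2)c(OCc2ccccc2)c(OCc2ccccc2)c1 | intermediate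
26 | CNP0321910.1: epicatechin 3-O-gallate-(4β→8)-epigallocatechin 3-O-gallate-(4β→8)-catechin 3-O-gallate | O=C(O[C@@H]1[C@@H](c2c(O)cc(O)c3c2O[C@H](c2ccc(O)c(O)c2)[C@@H](OC(=O)c2cc(O)c(O)c(O)c2)C3)c2c(O)cc(O)c([C@H]3c4c(O)cc(O)cc4O[C@H](c4ccc(O)c(O)c4)[C@@H]3OC(=O)c3cc(O)c(O)c(O)c3)c2O[C@@H]1c1cc(O)c(O)c(O)c1)c1cc(O)c(O)c(O)c1 | target

**Step count and risks**

Total step count: 15. Longest linear sequence: 7 steps (1, 2, 5, 6, 7, 14, 15).

Steps most likely to fail:

Step 5. The aldol addition to the hindered, electron-rich aldehyde may stay reversible while 4 is consumed by Tishchenko dimerisation. In the second stage, intermolecular substitution at the carbonyl-activated fluoroarenes or fragmentation of the 1,3-alkoxide ester may outrun ring closure. The fallback uses known chemistry and gives up the single flask. Setting out from 10 and 4, the catalytic asymmetric aldol–Tishchenko reaction with LaLi3(binaphthoxide)3 is run alone and diol monoester 12 is isolated by chromatography, free of excess 4. Ring C is then closed in a separate flask by alkoxide SNAr (KH, 18-crown-6, THF, high dilution), which comes back to the route at 13. This fallback makes no compound outside the list (F0).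

Step 14. The C4 cation of 16 may attack C6 of the middle unit or C6 of the lower unit of 24 instead of C8 of the middle unit, or 16 may condense with its own unblocked ring A. The fallback changes the order of assembly so that each coupling meets only one nucleophilic ring. Setting out from 16 and 22, coupling with excess monomer 22 (Me3SiOTf, CH2Cl2, −78 °C) should give the benzylated upper–middle dimer F1. DDQ with 2-ethoxyethanol then oxidises C4 of its middle unit, the only benzylic CH2 of a flavan ring, to the 4β-(2-ethoxyethoxy) dimer F2. Coupling of F2 with excess 19 (Me3SiOTf) comes back to the route at 25.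

Step 12. DDQ may abstract hydride from the benzylic CH2 groups of the galloyl benzyl ethers, or oxidation of the 3-O-acylated flavan at C4 may be sluggish. The fallback oxidises C4 before the gallate is in place. Setting out from 21, DDQ with 2-ethoxyethanol on the free 3-ol should give 4β-(2-ethoxyethoxy)-5,7,3',4',5'-penta-O-benzyl-epigallocatechin F3. Acylation of F3 with 15 (Et3N, DMAP, CH2Cl2) comes back to the route at 23.

Further compounds
F0 | step 5 | none | none
F1 | step 14 | benzylated upper–middle dimer: epicatechin gallate-(4β→8)-epigallocatechin gallate with all 15 phenols as benzyl ethers | O=C(O[C@@H]1Cc2c(OCc3ccccc3)cc(OCc3ccccc3)c([C@H]3c4c(OCc5ccccc5)cc(OCc5ccccc5)cc4O[C@H](c4ccc(OCc5ccccc5)c(OCc5ccccc5)c4)[C@@H]3OC(=O)c3cc(OCc4ccccc4)c(OCc4ccccc4)c(OCc4ccccc4)c3)c2O[C@@H]1c1cc(OCc2ccccc2)c(OCc2ccccc2)c(OCc2ccccc2)c1)c1cc(OCc2ccccc2)c(OCc2ccccc2)c(OCc2ccccc2)c1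
F2 | step 14 | benzylated upper–middle dimer carrying a 4β-(2-ethoxyethoxy) group at C4 of the middle unit | O=C(O[C@@H]1[C@@H](OCCOCC)c2c(OCc3ccccc3)cc(OCc3ccccc3)c([C@H]3c4c(OCc5ccccc5)cc(OCc5ccccc5)cc4O[C@H](c4ccc(OCc5ccccc5)c(OCc5ccccc5)c4)[C@@H]3OC(=O)c3cc(OCc4ccccc4)c(OCc4ccccc4)c(OCc4ccccc4)c3)c2O[C@@H]1c1cc(OCc2ccccc2)c(OCc2ccccc2)c(OCc2ccccc2)c1)c1cc(OCc2ccccc2)c(OCc2ccccc2)c(OCc2ccccc2)c1
F3 | step 12 | 4β-(2-ethoxyethoxy)-5,7,3',4',5'-penta-O-benzyl-epigallocatechin (3,4-trans) | O[C@@H]1[C@@H](OCCOCC)c2c(OCc3ccccc3)cc(OCc3ccccc3)cc2O[C@@H]1c1cc(OCc2ccccc2)c(OCc2ccccc2)c(OCc2ccccc2)c1
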